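**Plan**

- Numbering: the cyclohexene carbons run from C1' (the CH that carries coumarin A through its C6) via C2'=C3' (C3' bears the ring methyl), C4' and C5' to the quaternary C6' (methyl plus the E-styryl arm to C8 of coumarin B).
- Retrosynthesis cuts, in this order: C3'–CH3 (Negishi coupling of an enol triflate), C1'–C6 of coumarin A (conjugate arylation of an enone), the ring bonds C1'=C2' and C5'–C6' (Robinson annulation), and the C8–vinyl bond of coumarin B (Heck).
- Enabling feature: C6' lies between C1' and C5' and stands 1,4 to C3'. With C3' as a ketone, the ring is a 4,4-disubstituted cyclohex-2-enone, which comes apart into an α-branched aldehyde (C1', C6') and methyl vinyl ketone (C2' to C5').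
- Forward order: coumarin B (from umbelliferone) receives its side chain, the cyclohexenone ring closes in step 5, coumarin A (lactone ring closed separately in step 7) is attached at C1', and the C3' methyl comes last.
- Stereochemistry: C6' comes from the chiral primary amine catalyst of the annulation. C1' comes from the chiral diene–rhodium catalyst, which places the aryl group cis to the styryl arm. The E-alkene comes from the Heck step.

Key step: step 5

Remark on the chemistry (assumption): the sense of induction of the amine catalyst in step 5 and of the diene ligand in step 9 is taken by analogy from 2-arylpropanals and cyclohex-2-enone. Both antipodes of each are available, so the antipode that gives (S) at C6' and (S) at C1' is the one used.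

**Route**

Step 1
Reactants: 1 umbelliferone
Product: 2 7-hydroxy-8-iodo-2H-chromen-2-one
Conditions: I2, KI, 20% aq. NH3, rt; acidic work-up
Reagents that add atoms: iodine, II
Why: Electrophilic aromatic iodination of the phenoxide goes to C8, the carbon between the phenol oxygen and the ring oxygen, as is established for 7-hydroxycoumarins under iodine/ammonia conditions.

Step 2
Reactants: 2 7-hydroxy-8-iodo-2H-chromen-2-one
Product: 3 8-iodo-7-methoxy-2H-chromen-2-one
Conditions: MeI, K2CO3, acetone, reflux
Reagents that add atoms: iodomethane, CI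
Why: Williamson O-methylation of an acidic phenol is routine, and the lactone and the aryl iodide are inert to carbonate in acetone.

Step 3
Reactants: 3 8-iodo-7-methoxy-2H-chromen-2-one; 4 2-methylbut-3-en-1-ol (racemic)
Product: 5 (E)-8-(4-hydroxy-3-methylbut-1-en-1-yl)-7-methoxy-2H-chromen-2-one (racemic)
Conditions: Pd(OAc)2 (5 mol %), P(o-tol)3 (10 mol %), Et3N, DMF, 90 °C
Reagents that add atoms: none
Why: Mizoroki–Heck coupling places the aryl group on the terminal alkene carbon, and syn β-hydride elimination toward the benzylic hydrogen gives the E-styrene; phosphine/amine conditions are chosen to hold back chain walking toward the alcohol.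

Step 4
Reactants: 5 (E)-8-(4-hydroxy-3-methylbut-1-en-1-yl)-7-methoxy-2H-chromen-2-one
Product: 6 (E)-4-(7-methoxy-2-oxo-2H-chromen-8-yl)-2-methylbut-3-enal (racemic)
Conditions: Dess–Martin periodinane, pyridine, CH2Cl2, 0 °C to rt; used crude at once
Reagents that add atoms: none
Why: Buffered Dess–Martin oxidation converts homoallylic primary alcohols into β,γ-unsaturated aldehydes without double-bond migration, and any migration would in any case feed the same dienamine in step 5.

Step 5
Reactants: 6 (E)-4-(7-methoxy-2-oxo-2H-chromen-8-yl)-2-methylbut-3-enal; 7 methyl vinyl ketone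
Product: 10 (S)-4-[(E)-2-(7-methoxy-2-oxo-2H-chromen-8-yl)ethenyl]-4-methylcyclohex-2-en-1-one, via keto aldehyde 8 (not isolated), via aldol 9 (not isolated)
Conditions: 1-[(1R,2R)-2-aminocyclohexyl]-3-[3,5-bis(trifluoromethyl)phenyl]thiourea (20 mol %), PhCO2H (20 mol %), 7 (2 equiv, slow addition), toluene, rt; then p-TsOH·H2O (0.3 equiv), 60 °C
Reagents that add atoms: none
Why: The primary amine condenses with racemic 6 to a single dienamine N–C1'=C6'(CH3)–CH=CH–Ar, which erases the old α-stereocentre; its α-carbon C6' adds to thiourea-bound methyl vinyl ketone (Michael addition, C5'–C6'), and hydrolysis returns the catalyst and keto aldehyde 8. Acid then drives aldol addition of the methyl-side enol (C2') onto the aldehyde carbon C1' and dehydration of aldol 9 to the conjugated enone (C1'=C2'). The closest known reaction type is the amine-catalysed asymmetric Robinson annulation of α,α-disubstituted aldehydes with vinyl ketones. The ring closes in the 6-(enolexo)-exo-trig mode; enolisation toward C4' could only give a four-membered ring, and the aldehyde has no α-hydrogen. The C6' configuration is set by the catalyst, whose trans-cyclohexanediamine scaffold holds the hydrogen-bonded enone over one face of the E-dienamine so that the (S) centre results. The step needs α- over γ-attack and no [4+2] cycloaddition across the dienamine; the substrate favours this because the γ-carbon is benzylic to C8 of coumarin B, flanked by the methoxy group and the ring oxygen, and because α-attack keeps the styrene conjugation.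

Step 6
Reactants: 11 2-hydroxy-4-methoxybenzaldehyde
Product: 12 2-hydroxy-5-iodo-4-methoxybenzaldehyde
Conditions: ICl, AcOH, rt
Reagents that add atoms: iodine monochloride, ClI
Why: Electrophilic aromatic iodination goes para to the phenol and ortho to the methoxy group (C5), since C3 between the two oxygens is hindered.

Step 7
Reactants: 12 2-hydroxy-5-iodo-4-methoxybenzaldehyde; 13 ethyl 2-(triphenyl-λ5-phosphanylidene)acetate
Product: 15 6-iodo-7-methoxy-2H-chromen-2-one, via E-cinnamate ester 14 (not isolated)
Conditions: 13 (1.2 equiv), N,N-diethylaniline, reflux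
Reagents that add atoms: none
Why: Wittig olefination of the salicylaldehyde followed by thermal E-to-Z isomerisation and lactonisation is the classical coumarin synthesis, and the aryl iodide is untouched.

Step 8
Reactants: 15 6-iodo-7-methoxy-2H-chromen-2-one
Product: 16 (7-methoxy-2-oxo-2H-chromen-6-yl)zinc iodide (LiCl-complexed THF solution, titrated and used directly)
Conditions: Zn dust (activated with BrCH2CH2Br and Me3SiCl, 5 mol % each), LiCl, THF, 50 °C
Reagents that add atoms: zinc, [Zn]
Why: LiCl-mediated direct insertion of zinc into aryl iodides tolerates esters and lactones, so the arylzinc forms without attack on the coumarin carbonyl.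

Step 9
Reactants: 10 (S)-4-[(E)-2-(7-methoxy-2-oxo-2H-chromen-8-yl)ethenyl]-4-methylcyclohex-2-en-1-one; 16 (7-methoxy-2-oxo-2H-chromen-6-yl)zinc iodide
Product: 17 trimethyl{[(3S,4S)-3-(7-methoxy-2-oxo-2H-chromen-6-yl)-4-[(E)-2-(7-methoxy-2-oxo-2H-chromen-8-yl)ethenyl]-4-methylcyclohex-1-en-1-yl]oxy}silane
Conditions: [RhCl(C2H4)2]2 (2.5 mol %), (R,R)-2,5-diphenylbicyclo[2.2.2]octa-2,5-diene (5.5 mol %), 16 (1.8 equiv), Me3SiCl (1.8 equiv), THF, 20 to 40 °C; non-aqueous work-up (pentane/Et3N, filtration), used at once
Reagents that add atoms: chlorotrimethylsilane, C[Si](C)(C)Cl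
Why: In this rhodium-catalysed asymmetric 1,4-addition the aryl group passes from zinc to monovalent rhodium and adds across C1'=C2' of the ketone enone (far more reactive than the coumarin lactone alkenes) on the face fixed by the chiral diene, the one syn to the styryl arm, which gives (S) at C1'; Me3SiCl traps the enolate so that the enol double bond is fixed at C2'=C3'.

Step 10
Reactants: 17 silyl enol ether from step 9
Product: 18 (3S,4S)-3-(7-methoxy-2-oxo-2H-chromen-6-yl)-4-[(E)-2-(7-methoxy-2-oxo-2H-chromen-8-yl)ethenyl]-4-methylcyclohex-1-en-1-yl trifluoromethanesulfonate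
Conditions: CsF (anhydrous, 2 equiv), PhNTf2 (1.3 equiv), DME, rt; 0.5 M HCl wash
Reagents that add atoms: N-phenylbis(trifluoromethanesulfonimide), O=S(=O)(N(c1ccccc1)S(=O)(=O)C(F)(F)F)C(F)(F)F
Why: Fluoride-induced desilylation releases the caesium enolate regiospecifically and PhNTf2 triflates it on oxygen, a known conversion of silyl enol ethers into enol triflates that avoids the alkyllithium reagents a coumarin would not survive.

Step 11
Reactants: 18 enol triflate from step 10
Product: 19 7-methoxy-8-{(E)-2-[(1S,2S)-2-(7-methoxy-2-oxo-2H-chromen-6-yl)-1,4-dimethylcyclohex-3-en-1-yl]ethenyl}-2H-chromen-2-one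
Conditions: Pd(PPh3)4 (5 mol %), Me2Zn (2 equiv, toluene solution), THF, 0 to 45 °C; aq. NH4Cl
Reagents that add atoms: dimethylzinc, C[Zn]C
Why: Negishi coupling (oxidative addition of zerovalent palladium into the C–OTf bond, methyl transfer from zinc, reductive elimination) puts the methyl on C3' without moving the alkene or touching C1', and dimethylzinc alone does not add to the coumarins.

**Compound list**

1 | umbelliferone (7-hydroxy-2H-chromen-2-one) | O=c1ccc2ccc(O)cc2o1 | starting material
2 | 7-hydroxy-8-iodo-2H-chromen-2-one | O=c1ccc2ccc(O)c(I)c2o1 | intermediate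
3 | 8-iodo-7-methoxy-2H-chromen-2-one | COc1ccc2ccc(=O)oc2c1I | intermediate
4 | 2-methylbut-3-en-1-ol (racemic) | C=CC(C)CO | starting material
5 | (E)-8-(4-hydroxy-3-methylbut-1-en-1-yl)-7-methoxy-2H-chromen-2-one (racemic) | CC(CO)/C=C/c1c(OC)ccc2ccc(=O)oc12 | intermediate
6 | (E)-4-(7-methoxy-2-oxo-2H-chromen-8-yl)-2-methylbut-3-enal (racemic) | CC(C=O)/C=C/c1c(OC)ccc2ccc(=O)oc12 | intermediate
7 | methyl vinyl ketone (but-3-en-2-one) | CC(=O)C=C | starting material
8 | (S)-2-[(E)-2-(7-methoxy-2-oxo-2H-chromen-8-yl)ethenyl]-2-methyl-5-oxohexanal | O=C[C@@](C)(CCC(C)=O)/C=C/c1c(OC)ccc2ccc(=O)oc12 | intermediate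
9 | (4S)-3-hydroxy-4-[(E)-2-(7-methoxy-2-oxo-2H-chromen-8-yl)ethenyl]-4-methylcyclohexan-1-one (C3 epimers) | OC1CC(=O)CC[C@@]1(C)/C=C/c1c(OC)ccc2ccc(=O)oc12 | intermediate
10 | (S)-4-[(E)-2-(7-methoxy-2-oxo-2H-chromen-8-yl)ethenyl]-4-methylcyclohex-2-en-1-one | C1=CC(=O)CC[C@@]1(C)/C=C/c1c(OC)ccc2ccc(=O)oc12 | intermediate
11 | 2-hydroxy-4-methoxybenzaldehyde | COc1ccc(C=O)c(O)c1 | starting material
12 | 2-hydroxy-5-iodo-4-methoxybenzaldehyde | O=Cc1cc(I)c(OC)cc1O | intermediate
13 | ethyl 2-(triphenyl-λ5-phosphanylidene)acetate | CCOC(=O)C=P(c1ccccc1)(c1ccccc1)c1ccccc1 | starting material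
14 | ethyl (E)-3-(2-hydroxy-5-iodo-4-methoxyphenyl)prop-2-enoate | CCOC(=O)/C=C/c1cc(I)c(OC)cc1O | intermediate
15 | 6-iodo-7-methoxy-2H-chromen-2-one | COc1cc2oc(=O)ccc2cc1I | intermediate
16 | (7-methoxy-2-oxo-2H-chromen-6-yl)zinc iodide | COc1cc2oc(=O)ccc2cc1[Zn]I | intermediate
17 | trimethyl{[(3S,4S)-3-(7-methoxy-2-oxo-2H-chromen-6-yl)-4-[(E)-2-(7-methoxy-2-oxo-2H-chromen-8-yl)ethenyl]-4-methylcyclohex-1-en-1-yl]oxy}silane | COc1cc2oc(=O)ccc2cc1[C@H]1C=C(O[Si](C)(C)C)CC[C@@]1(C)/C=C/c1c(OC)ccc2ccc(=O)oc12 | intermediate
18 | (3S,4S)-3-(7-methoxy-2-oxo-2H-chromen-6-yl)-4-[(E)-2-(7-methoxy-2-oxo-2H-chromen-8-yl)ethenyl]-4-methylcyclohex-1-en-1-yl trifluoromethanesulfonate | COc1cc2oc(=O)ccc2cc1[C@H]1C=C(OS(=O)(=O)C(F)(F)F)CC[C@@]1(C)/C=C/c1c(OC)ccc2ccc(=O)oc12 | intermediate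
19 | 7-methoxy-8-{(E)-2-[(1S,2S)-2-(7-methoxy-2-oxo-2H-chromen-6-yl)-1,4-dimethylcyclohex-3-en-1-yl]ethenyl}-2H-chromen-2-one | COc1cc2oc(=O)ccc2cc1[C@H]1C=C(C)CC[C@@]1(C)/C=C/c1c(OC)ccc2ccc(=O)oc12 | target

**Step count and risks**

Total steps: 11. Longest linear sequence: 8 steps (steps 1, 2, 3, 4, 5, 9, 10, 11); steps 6 to 8 form the side branch that joins in step 9.

Steps most likely to fail:

1. Step 5. The dienamine may react at its γ-carbon or in a [4+2] sense instead of at C6'. The primary amine may be alkylated by methyl vinyl ketone and stop turning over. Facial selectivity on this α-alkenyl aldehyde may be low. Fallback (sets out from 3, comes back at 10): the quaternary centre is made by an asymmetric Diels–Alder reaction instead of enamine chemistry. Commercial (E)-3-(tert-butyldimethylsilyloxy)-N,N-dimethylbuta-1,3-dien-1-amine and methacrolein are combined with the trivalent chromium complex (salen)CrSbF6 (salen = N,N'-bis(3,5-di-tert-butylsalicylidene)-trans-cyclohexane-1,2-diamine dianion, antipode chosen for the (1R) centre; CH2Cl2, 4 Å sieves, −40 °C). This should give the endo adduct (1R,2S)-4-[(tert-butyldimethylsilyl)oxy]-2-(dimethylamino)-1-methylcyclohex-3-ene-1-carbaldehyde F1. Wittig methylenation (Ph3P=CH2, THF) gives (1S,6S)-3-[(tert-butyldimethylsilyl)oxy]-6-ethenyl-N,N,6-trimethylcyclohex-2-en-1-amine F2. Dilute HCl in THF hydrolyses the silyl enol ether and eliminates dimethylamine to (S)-4-ethenyl-4-methylcyclohex-2-en-1-one F3. Mizoroki–Heck coupling of F3 with iodide 3 (Pd(OAc)2, P(o-tol)3, Et3N, DMF, 90 °C) then gives 10; after insertion only benzylic β-hydrogens are available, so the E-styrene is the only expected Heck product.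

2. Step 9. Carbometalation at C1' beside the quaternary carbon may be slow, the aryl group may add to a coumarin C3=C4 bond instead, catalyst control of the C1' face may be incomplete, and the trimethylsilyl group may be lost on work-up. Fallback (sets out from 10 and 15, comes back at 18): a nickel-catalysed reductive conjugate addition uses the aryl iodide directly, with no organozinc reagent. Enone 10, iodide 15 and Et3SiCl are treated with NiCl2(dme) (10 mol %), neocuproine (10 mol %) and Mn powder in DMF at rt. The allylnickel pathway engages only the ketone enone and should give triethyl{[(3S,4S)-3-(7-methoxy-2-oxo-2H-chromen-6-yl)-4-[(E)-2-(7-methoxy-2-oxo-2H-chromen-8-yl)ethenyl]-4-methylcyclohex-1-en-1-yl]oxy}silane F4 together with its C1' epimer. CsF/PhNTf2 as in step 10 converts the more robust triethylsilyl ether into 18. Face selection then rests on the substrate, and the C1' epimers are separated at 18.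

3. Step 3. After insertion, β-hydride elimination may go toward the methyl-bearing carbon, followed by chain walking to double-bond isomers or to the saturated aldehyde, and insertion at the di-ortho-substituted iodide may be slow. Fallback (sets out from 4, comes back at 5): cross-metathesis of 4 with vinylboronic acid pinacol ester (second-generation Grubbs catalyst, CH2Cl2, 40 °C) gives (E)-2-methyl-4-(4,4,5,5-tetramethyl-1,3,2-dioxaborolan-2-yl)but-3-en-1-ol F5. Suzuki–Miyaura coupling of F5 with iodide 3 (Pd(dppf)Cl2, K3PO4, dioxane/H2O, 70 °C) gives 5 with the alkene position and E geometry fixed by the boronate.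

Further compounds
F1 | step 5 | (1R,2S)-4-[(tert-butyldimethylsilyl)oxy]-2-(dimethylamino)-1-methylcyclohex-3-ene-1-carbaldehyde | O=C[C@]1(C)CCC(O[Si](C)(C)C(C)(C)C)=C[C@@H]1N(C)C
F2 | step 5 | (1S,6S)-3-[(tert-butyldimethylsilyl)oxy]-6-ethenyl-N,N,6-trimethylcyclohex-2-en-1-amine | C=C[C@]1(C)CCC(O[Si](C)(C)C(C)(C)C)=C[C@@H]1N(C)C
F3 | step 5 | (S)-4-ethenyl-4-methylcyclohex-2-en-1-one | C1=CC(=O)CC[C@@]1(C)C=C
F4 | step 9 | triethyl{[(3S,4S)-3-(7-methoxy-2-oxo-2H-chromen-6-yl)-4-[(E)-2-(7-methoxy-2-oxo-2H-chromen-8-yl)ethenyl]-4-methylcyclohex-1-en-1-yl]oxy}silane | COc1cc2oc(=O)ccc2cc1[C@H]1C=C(O[Si](CC)(CC)CC)CC[C@@]1(C)/C=C/c1c(OC)ccc2ccc(=O)oc12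
F5 | step 3 | (E)-2-methyl-4-(4,4,5,5-tetramethyl-1,3,2-dioxaborolan-2-yl)but-3-en-1-ol | CC(CO)/C=C/B1OC(C)(C)C(C)(C)O1
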